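**Retrosynthetic overview**
1. Target 29 ⇒ ester C–O bond: core amino alcohol 21 + silyl-protected (2E,6S)-hydroxy acid 26, the acid coming from (S)-citronellol 22 by allylic oxidation.
2. 21 ⇒ bicyclic N-tosyl hemiaminal 16: C1–OH to C1–H, hydrogenation of C3=C4 from the convex face (sets C4), N-tosyl exchanged for N-methyl.
3. 16 ⇒ acyclic aldehyde/N-tosyl-1-azadiene 13 by one amine-catalysed intramolecular inverse-electron-demand aza-[4+2]: bond C4a–C7a closes the cyclopentane ring first, bond N2–C1 then closes the piperidine ring in the same operation.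
4. Enabling feature: the C1 aldehyde (its α-carbon C7a becomes an enamine nucleophile) and the electron-poor azadiene N2=C3–C4=C4a sit at the two ends of the three-carbon tether C5–C6–C7, which already carries the C6–O and C7–CH3 stereocentres; bond C7a–C4a is therefore a five-ring closure that leaves N2 beside C1 for the six-ring closure.
5. 13 ⇒ anti-crotylation of 4-methylpent-3-enal 2 with (E)-but-2-ene 3 (sets C6 and C7); vinyl → CH2CHO, prenyl → (E)-enal → N-sulfonyl imine.

Key step: step 8

Remark: locants C1–C7a are those of the cyclopenta[c]pyridine core; the carbinol/aminal carbon C1 of 15 and 16 is taken as a mixture of epimers (no descriptor in the SMILES) because it becomes CH2 in step 9.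

**Step 1**
Reactants: 1 4-methylpent-3-en-1-ol
Product: 2 4-methylpent-3-enal
Conditions: Dess–Martin periodinane, NaHCO3, CH2Cl2, 0 °C; crude aldehyde used at once
Reagents that add atoms: none
Why: Dess–Martin oxidation under bicarbonate buffering takes the primary alcohol to the aldehyde without acid or base strong enough to move the trisubstituted double bond into conjugation.

**Step 2**
Reactants: 2 4-methylpent-3-enal; 3 (E)-but-2-ene
Product: 5 (3S,4R)-3,7-dimethylocta-1,6-dien-4-ol, via borinate ester 4 (not isolated)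
Conditions: 3, KOt-Bu, n-BuLi, THF, −78 to −45 °C; (−)-B-methoxydiisopinocampheylborane [(+)-α-pinene series], −78 °C; BF3·OEt2; 2, −78 °C; then NaOH, H2O2, 0 °C to rt
Reagents that add atoms: none
Why: Brown crotylation through a closed chair (Zimmerman–Traxler) transition state, in which the (E)-crotyl geometry gives the 3,4-anti pair and the isopinocampheyl groups of this series are expected to direct attack to the Si face of the aldehyde, setting C4 as R and C3 as S (the later C6 and C7 of the core).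

**Step 3**
Reactants: 5 (3S,4R)-3,7-dimethylocta-1,6-dien-4-ol
Product: 6 {[(3S,4R)-3,7-dimethylocta-1,6-dien-4-yl]oxymethyl}benzene
Conditions: NaH, BnBr, n-Bu4NI (cat.), THF/DMF, 0 °C to rt
Reagents that add atoms: benzyl bromide, BrCc1ccccc1
Why: Williamson ether synthesis on the alkoxide, which touches no stereocentre and gives an ether that survives all steps up to the hydrogenation.

**Step 4**
Reactants: 6 {[(3S,4R)-3,7-dimethylocta-1,6-dien-4-yl]oxymethyl}benzene
Product: 8 (3S,4R)-4-(benzyloxy)-3,7-dimethyloct-6-en-1-ol, via B-alkyl-9-borabicyclononane 7 (not isolated)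
Conditions: 9-borabicyclo[3.3.1]nonane (9-BBN), THF, 0 °C to rt; then NaOH, H2O2, 0 °C
Reagents that add atoms: hydrogen peroxide, OO
Why: Hydroboration–oxidation, in which 9-BBN adds anti-Markovnikov to the monosubstituted vinyl group far faster than to the trisubstituted alkene and the C–B bond is oxidised to the primary alcohol.

**Step 5**
Reactants: 8 (3S,4R)-4-(benzyloxy)-3,7-dimethyloct-6-en-1-ol
Product: 10 (2E,5R,6S)-5-(benzyloxy)-8-hydroxy-2,6-dimethyloct-2-enal, via allylic diol 9 (not isolated)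
Conditions: SeO2 (cat.), t-BuOOH, CH2Cl2, rt; then MnO2, CH2Cl2, rt
Reagents that add atoms: tert-butyl hydroperoxide, CC(C)(C)OO
Why: SeO2 allylic oxidation (ene reaction, then [2,3]-sigmatropic shift) attacks the (E)-methyl group at the more substituted alkene terminus, and MnO2 then oxidises only the allylic alcohol of diol 9, so the (E)-enal forms while the saturated primary alcohol stays.

**Step 6**
Reactants: 10 (2E,5R,6S)-5-(benzyloxy)-8-hydroxy-2,6-dimethyloct-2-enal; 11 4-methylbenzenesulfonamide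
Product: 12 N-[(1E,2E,5R,6S)-5-(benzyloxy)-8-hydroxy-2,6-dimethyloct-2-en-1-ylidene]-4-methylbenzenesulfonamide
Conditions: Ti(OEt)4, CH2Cl2, 40 °C
Reagents that add atoms: none
Why: Ti(OEt)4 serves as Lewis acid and water scavenger for the condensation of the sulfonamide with the enal carbonyl to the conjugated (E)-N-sulfonyl imine (a 1-azadiene), while the remote alcohol only exchanges reversibly onto titanium.

**Step 7**
Reactants: 12 N-[(1E,2E,5R,6S)-5-(benzyloxy)-8-hydroxy-2,6-dimethyloct-2-en-1-ylidene]-4-methylbenzenesulfonamide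
Product: 13 N-[(1E,2E,5R,6S)-5-(benzyloxy)-2,6-dimethyl-8-oxooct-2-en-1-ylidene]-4-methylbenzenesulfonamide
Conditions: Dess–Martin periodinane, NaHCO3, CH2Cl2, 0 °C to rt
Reagents that add atoms: none
Why: Dess–Martin oxidation is neutral and water-free, so the primary alcohol should go to the aldehyde without hydrolysis of the N-sulfonyl imine or epimerisation of the β-methyl centre.

**Step 8**
Reactants: 13 N-[(1E,2E,5R,6S)-5-(benzyloxy)-2,6-dimethyl-8-oxooct-2-en-1-ylidene]-4-methylbenzenesulfonamide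
Product: 16 (4aR,6R,7S,7aR)-6-(benzyloxy)-4,7-dimethyl-2-tosyl-2,4a,5,6,7,7a-hexahydro-1H-cyclopenta[c]pyridin-1-ol (C1 epimers), via enamine 14 (not isolated), via bicyclic aminal 15 (not isolated)
Conditions: (R)-2-[diphenyl(trimethylsilyloxy)methyl]pyrrolidine (20 mol%), PhCO2H (20 mol%), MeCN, 0 °C to rt
Reagents that add atoms: none
Why: The secondary amine condenses with the C1 aldehyde to the (E)-enamine 14, whose nucleophilic C7a adds to C4a, the terminus of the electron-poor N-sulfonyl-1-azadiene N2=C3–C4=C4a, and the sulfonamide nitrogen set free by this addition closes on the C1 iminium carbon to give aminal 15, which hydrolyses to hemiaminal 16 and returns the catalyst (a formal inverse-electron-demand aza-[4+2]). The closest known reactions are the amine-catalysed inverse-electron-demand aza-Diels–Alder reaction of N-sulfonyl-1-azadienes with enolisable aldehydes and the intramolecular enamine/enal cycloaddition used for iridoid lactols. The cyclopentane ring closes by a 5-exo-trig Michael-type attack of C7a on C4a across the C5–C6–C7 tether, and the tetrahydropyridine ring by 6-exo-trig attack of N2 on the exocyclic iminium bond at C1, together a suprafacial [4+2] closure. C7a is set by the enamine face that reacts: the diphenyl(silyloxy)methyl group of the (R)-catalyst shields one face and the existing C7 methyl group prefers to end trans to C1, both pointing to 7aR. C4a is expected cis to C7a because only the compact, tether-endo arrangement keeps N2 within reach of C1, and this places the new ring trans to the C6 benzyloxy group; the C1 carbinol centre is of no consequence. The step needs attack at C4a and not at C3, together with cis ring fusion: the three-atom tether rules out 1,2-addition (it would need an (E)-alkene in a seven-membered ring), the (E,E)-azadiene presents C4a with its hydrogen inside, and the sulfonyl group both activates C4a and makes N2 a good internal nucleophile.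

**Step 9**
Reactants: 16 (4aR,6R,7S,7aR)-6-(benzyloxy)-4,7-dimethyl-2-tosyl-2,4a,5,6,7,7a-hexahydro-1H-cyclopenta[c]pyridin-1-ol (C1 epimers)
Product: 17 (4aR,6R,7S,7aR)-6-(benzyloxy)-4,7-dimethyl-2-tosyl-2,4a,5,6,7,7a-hexahydro-1H-cyclopenta[c]pyridine
Conditions: Et3SiH, BF3·OEt2, CH2Cl2, −78 °C
Reagents that add atoms: none
Why: Ionic reduction, in which BF3 ionises the hemiaminal to an N-sulfonyliminium ion at C1 that should be captured by hydride from the silane at low temperature before it can lose the C7a proton, so C1 becomes CH2 and the four ring stereocentres are kept.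

**Step 10**
Reactants: 17 (4aR,6R,7S,7aR)-6-(benzyloxy)-4,7-dimethyl-2-tosyl-2,4a,5,6,7,7a-hexahydro-1H-cyclopenta[c]pyridine
Product: 18 (4R,4aS,6R,7S,7aR)-4,7-dimethyl-2-tosyloctahydro-1H-cyclopenta[c]pyridin-6-ol
Conditions: H2 (3 atm), Pd(OH)2/C, EtOH, rt
Reagents that add atoms: none
Why: Heterogeneous hydrogenation should add hydrogen to the trisubstituted ene-sulfonamide from the convex face of the cis-fused bicycle, anti to the cyclopentane carbon C5 on C4a, which puts the new C4 hydrogen cis to H4a and the C4 methyl group on the concave side (4R), while the benzyl ether is hydrogenolysed in the same operation.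

**Step 11**
Reactants: 18 (4R,4aS,6R,7S,7aR)-4,7-dimethyl-2-tosyloctahydro-1H-cyclopenta[c]pyridin-6-ol
Product: 19 (4R,4aS,6R,7S,7aR)-4,7-dimethyloctahydro-1H-cyclopenta[c]pyridin-6-ol
Conditions: NaC10H8 (sodium naphthalenide, excess), DME, −78 °C; then H2O
Reagents that add atoms: none
Why: Reductive desulfonylation by single-electron transfer to the arenesulfonyl group cleaves the N–S bond without touching any stereocentre.

**Step 12**
Reactants: 19 (4R,4aS,6R,7S,7aR)-4,7-dimethyloctahydro-1H-cyclopenta[c]pyridin-6-ol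
Product: 21 (4R,4aS,6R,7S,7aR)-2,4,7-trimethyloctahydro-1H-cyclopenta[c]pyridin-6-ol, via N-hydroxymethyl amine 20 (not isolated)
Conditions: aq. HCHO, H2 (1 atm), Pd/C, MeOH, rt
Reagents that add atoms: formaldehyde, C=O
Why: Reductive amination, in which formaldehyde condenses with the secondary amine to the carbinolamine/iminium ion that is hydrogenated to the N-methyl group while the secondary alcohol is inert.

**Step 13**
Reactants: 22 (3S)-3,7-dimethyloct-6-en-1-ol [(S)-citronellol]
Product: 23 tert-butyl{[(3S)-3,7-dimethyloct-6-en-1-yl]oxy}dimethylsilane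
Conditions: TBSCl, imidazole, CH2Cl2, rt
Reagents that add atoms: tert-butyldimethylsilyl chloride, CC(C)(C)[Si](C)(C)Cl
Why: Standard silylation of the primary alcohol, which carries the (S)-methyl centre of the side chain unchanged from the chiral pool.

**Step 14**
Reactants: 23 tert-butyl{[(3S)-3,7-dimethyloct-6-en-1-yl]oxy}dimethylsilane
Product: 25 (2E,6S)-8-[(tert-butyldimethylsilyl)oxy]-2,6-dimethyloct-2-enal, via allylic alcohol 24 (not isolated)
Conditions: SeO2 (cat.), t-BuOOH, CH2Cl2, rt; then MnO2, CH2Cl2, rt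
Reagents that add atoms: tert-butyl hydroperoxide, CC(C)(C)OO
Why: The same SeO2 allylic oxidation as in step 5 functionalises the (E)-methyl group of the prenyl terminus, and MnO2 takes the allylic alcohol to the (E)-enal.

**Step 15**
Reactants: 25 (2E,6S)-8-[(tert-butyldimethylsilyl)oxy]-2,6-dimethyloct-2-enal
Product: 26 (2E,6S)-8-[(tert-butyldimethylsilyl)oxy]-2,6-dimethyloct-2-enoic acid
Conditions: NaClO2, NaH2PO4, 2-methylbut-2-ene, t-BuOH/H2O, 0 °C to rt
Reagents that add atoms: sodium chlorite, [Na+].[O-]Cl=O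
Why: Pinnick oxidation converts the enal into the enoic acid without isomerising the (E)-double bond, the hypochlorite being trapped by the added alkene.

**Step 16**
Reactants: 26 (2E,6S)-8-[(tert-butyldimethylsilyl)oxy]-2,6-dimethyloct-2-enoic acid; 21 (4R,4aS,6R,7S,7aR)-2,4,7-trimethyloctahydro-1H-cyclopenta[c]pyridin-6-ol
Product: 28 (4R,4aS,6R,7S,7aR)-2,4,7-trimethyloctahydro-1H-cyclopenta[c]pyridin-6-yl (2E,6S)-8-[(tert-butyldimethylsilyl)oxy]-2,6-dimethyloct-2-enoate, via mixed anhydride 27 (not isolated)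
Conditions: 26, 2,4,6-trichlorobenzoyl chloride, Et3N, THF, rt; then 21, DMAP, toluene, rt to 40 °C
Reagents that add atoms: none
Why: Yamaguchi esterification, in which DMAP attacks the less hindered enoyl carbonyl of the mixed anhydride and the acylpyridinium ion acylates the hindered secondary alcohol with retention at C6, the tertiary amine not interfering.

**Step 17**
Reactants: 28 (4R,4aS,6R,7S,7aR)-2,4,7-trimethyloctahydro-1H-cyclopenta[c]pyridin-6-yl (2E,6S)-8-[(tert-butyldimethylsilyl)oxy]-2,6-dimethyloct-2-enoate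
Product: 29 (4R,4aS,6R,7S,7aR)-2,4,7-trimethyloctahydro-1H-cyclopenta[c]pyridin-6-yl (2E,6S)-8-hydroxy-2,6-dimethyloct-2-enoate (target)
Conditions: HF·pyridine, pyridine, THF, 0 °C to rt
Reagents that add atoms: none
Why: Fluoride-mediated desilylation frees the primary alcohol while the enoate ester, the tertiary amine and all stereocentres are inert.

**Compound list**
1 | 4-methylpent-3-en-1-ol | CC(C)=CCCO | starting material
2 | 4-methylpent-3-enal | CC(C)=CCC=O | intermediate
3 | (E)-but-2-ene | C/C=C/C | starting material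
4 | (3S,4R)-3,7-dimethylocta-1,6-dien-4-yl diisopinocampheylborinate (not isolated) | CC(C)=CC[C@@H](OB([C@@H]1C[C@@H]2C[C@H]([C@H]1C)C2(C)C)[C@@H]1C[C@@H]2C[C@H]([C@H]1C)C2(C)C)[C@@H](C)C=C | intermediate
5 | (3S,4R)-3,7-dimethylocta-1,6-dien-4-ol | CC(C)=CC[C@@H](O)[C@@H](C)C=C | intermediate
6 | {[(3S,4R)-3,7-dimethylocta-1,6-dien-4-yl]oxymethyl}benzene | CC(C)=CC[C@@H](OCc1ccccc1)[C@@H](C)C=C | intermediate
7 | 9-[(3S,4R)-4-(benzyloxy)-3,7-dimethyloct-6-en-1-yl]-9-borabicyclo[3.3.1]nonane (not isolated) | CC(C)=CC[C@@H](OCc1ccccc1)[C@@H](C)CCB1C2CCCC1CCC2 | intermediate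
8 | (3S,4R)-4-(benzyloxy)-3,7-dimethyloct-6-en-1-ol | CC(C)=CC[C@@H](OCc1ccccc1)[C@@H](C)CCO | intermediate
9 | (2E,5R,6S)-5-(benzyloxy)-2,6-dimethyloct-2-ene-1,8-diol (not isolated) | OC/C(C)=C/C[C@@H](OCc1ccccc1)[C@@H](C)CCO | intermediate
10 | (2E,5R,6S)-5-(benzyloxy)-8-hydroxy-2,6-dimethyloct-2-enal | O=C/C(C)=C/C[C@@H](OCc1ccccc1)[C@@H](C)CCO | intermediate
11 | 4-methylbenzenesulfonamide | Cc1ccc(cc1)S(N)(=O)=O | starting material
12 | N-[(1E,2E,5R,6S)-5-(benzyloxy)-8-hydroxy-2,6-dimethyloct-2-en-1-ylidene]-4-methylbenzenesulfonamide | Cc1ccc(cc1)S(=O)(=O)/N=C/C(C)=C/C[C@@H](OCc1ccccc1)[C@@H](C)CCO | intermediate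
13 | N-[(1E,2E,5R,6S)-5-(benzyloxy)-2,6-dimethyl-8-oxooct-2-en-1-ylidene]-4-methylbenzenesulfonamide | Cc1ccc(cc1)S(=O)(=O)/N=C/C(C)=C/C[C@@H](OCc1ccccc1)[C@@H](C)CC=O | intermediate
14 | (E)-enamine of 13 with (R)-2-[diphenyl(trimethylsilyloxy)methyl]pyrrolidine (not isolated) | Cc1ccc(cc1)S(=O)(=O)/N=C/C(C)=C/C[C@@H](OCc1ccccc1)[C@@H](C)/C=C/N1CCC[C@@H]1C(O[Si](C)(C)C)(c1ccccc1)c1ccccc1 | intermediate
15 | (4aR,6R,7S,7aR)-6-(benzyloxy)-4,7-dimethyl-1-{(R)-2-[diphenyl(trimethylsilyloxy)methyl]pyrrolidin-1-yl}-2-tosyl-2,4a,5,6,7,7a-hexahydro-1H-cyclopenta[c]pyridine, C1 epimers (not isolated) | c1ccccc1CO[C@@H]1C[C@@H]2[C@@H](C(N3CCC[C@@H]3C(O[Si](C)(C)C)(c3ccccc3)c3ccccc3)N(S(=O)(=O)c3ccc(C)cc3)C=C2C)[C@@H]1C | intermediate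
16 | (4aR,6R,7S,7aR)-6-(benzyloxy)-4,7-dimethyl-2-tosyl-2,4a,5,6,7,7a-hexahydro-1H-cyclopenta[c]pyridin-1-ol, C1 epimers | c1ccccc1CO[C@@H]1C[C@@H]2[C@@H](C(O)N(S(=O)(=O)c3ccc(C)cc3)C=C2C)[C@@H]1C | intermediate
17 | (4aR,6R,7S,7aR)-6-(benzyloxy)-4,7-dimethyl-2-tosyl-2,4a,5,6,7,7a-hexahydro-1H-cyclopenta[c]pyridine | c1ccccc1CO[C@@H]1C[C@@H]2[C@@H](CN(S(=O)(=O)c3ccc(C)cc3)C=C2C)[C@@H]1C | intermediate
18 | (4R,4aS,6R,7S,7aR)-4,7-dimethyl-2-tosyloctahydro-1H-cyclopenta[c]pyridin-6-ol | O[C@@H]1C[C@@H]2[C@@H](CN(S(=O)(=O)c3ccc(C)cc3)C[C@@H]2C)[C@@H]1C | intermediate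
19 | (4R,4aS,6R,7S,7aR)-4,7-dimethyloctahydro-1H-cyclopenta[c]pyridin-6-ol | O[C@@H]1C[C@@H]2[C@@H](CNC[C@@H]2C)[C@@H]1C | intermediate
20 | (4R,4aS,6R,7S,7aR)-2-(hydroxymethyl)-4,7-dimethyloctahydro-1H-cyclopenta[c]pyridin-6-ol (not isolated) | O[C@@H]1C[C@@H]2[C@@H](CN(CO)C[C@@H]2C)[C@@H]1C | intermediate
21 | (4R,4aS,6R,7S,7aR)-2,4,7-trimethyloctahydro-1H-cyclopenta[c]pyridin-6-ol | O[C@@H]1C[C@@H]2[C@@H](CN(C)C[C@@H]2C)[C@@H]1C | intermediate
22 | (3S)-3,7-dimethyloct-6-en-1-ol [(S)-citronellol] | C[C@@H](CCC=C(C)C)CCO | starting material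
23 | tert-butyl{[(3S)-3,7-dimethyloct-6-en-1-yl]oxy}dimethylsilane | C[C@@H](CCC=C(C)C)CCO[Si](C)(C)C(C)(C)C | intermediate
24 | (2E,6S)-8-[(tert-butyldimethylsilyl)oxy]-2,6-dimethyloct-2-en-1-ol (not isolated) | C[C@@H](CC/C=C(\C)CO)CCO[Si](C)(C)C(C)(C)C | intermediate
25 | (2E,6S)-8-[(tert-butyldimethylsilyl)oxy]-2,6-dimethyloct-2-enal | C[C@@H](CC/C=C(\C)C=O)CCO[Si](C)(C)C(C)(C)C | intermediate
26 | (2E,6S)-8-[(tert-butyldimethylsilyl)oxy]-2,6-dimethyloct-2-enoic acid | C[C@@H](CC/C=C(\C)C(O)=O)CCO[Si](C)(C)C(C)(C)C | intermediate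
27 | (2E,6S)-8-[(tert-butyldimethylsilyl)oxy]-2,6-dimethyloct-2-enoic 2,4,6-trichlorobenzoic anhydride (not isolated) | C[C@@H](CC/C=C(\C)C(=O)OC(=O)c1c(Cl)cc(Cl)cc1Cl)CCO[Si](C)(C)C(C)(C)C | intermediate
28 | (4R,4aS,6R,7S,7aR)-2,4,7-trimethyloctahydro-1H-cyclopenta[c]pyridin-6-yl (2E,6S)-8-[(tert-butyldimethylsilyl)oxy]-2,6-dimethyloct-2-enoate | C/C(=C\CC[C@H](C)CCO[Si](C)(C)C(C)(C)C)C(=O)O[C@@H]1C[C@@H]2[C@@H](CN(C)C[C@@H]2C)[C@@H]1C | intermediate
29 | (4R,4aS,6R,7S,7aR)-2,4,7-trimethyloctahydro-1H-cyclopenta[c]pyridin-6-yl (2E,6S)-8-hydroxy-2,6-dimethyloct-2-enoate | C/C(=C\CC[C@H](C)CCO)C(=O)O[C@@H]1C[C@@H]2[C@@H](CN(C)C[C@@H]2C)[C@@H]1C | target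

**Step count**
Total: 17 steps. Longest linear sequence: 14 steps (steps 1–12, 16 and 17).

**Steps most likely to fail**

Step 8. The N-sulfonyl imine may hydrolyse or undergo γ-deprotonation before the enamine adds, or the addition may proceed with poor facial control and stop at an open-chain trans Michael adduct that cannot close onto C1. The fallback sets out from 10 and comes back at 21, building the two rings and the nitrogen in separate operations. Dess–Martin oxidation of 10 would give (2E,5R,6S)-5-(benzyloxy)-2,6-dimethyloct-2-enedial F1. Stoichiometric N-methylaniline with molecular sieves should form the enamine of the saturated aldehyde, which undergoes the known intramolecular enamine/enal cycloaddition to the cis-fused N-methylanilino acetal F2. Aqueous acid would hydrolyse it to the lactol F3. Hydrogenation of the enol ether over Rh/Al2O3 from the convex face would give the saturated lactol F4. NaBH4 would open it to the diol F5, MsCl/Et3N would give the bis(methanesulfonate) F6, and heating with methylamine would close the piperidine ring by double displacement to the N-methyl benzyl ether F7. Hydrogenolysis over Pd(OH)2/C returns to 21.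

Step 9. Ionisation at C1 next to the ene-sulfonamide may be followed by loss of the C7a proton (dehydration to a 1,2-dihydropyridine) instead of hydride capture, which would erase the C7a stereocentre. The fallback sets out from 16 and comes back at 18 by reversing the order of the two reductions. Hydrogenation of 16 over Pd(OH)2/C would first saturate C3=C4 and remove the benzyl group to give the saturated hemiaminal diol F8. Its simple N-sulfonyliminium ion has no conjugating enamide and should be reduced cleanly with Et3SiH/BF3·OEt2 to 18.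

Step 10. Hydrogen delivery to the hindered trisubstituted ene-sulfonamide may be slow or may occur with poor facial selectivity at C4. The fallback sets out from 17 and comes back at 19 and replaces surface hydrogenation by ionic hydrogenation. Et3SiH in CF3CO2H/CH2Cl2 should protonate C4 axially, anti to C5, and reduce the resulting N-sulfonyliminium ion at C3 to give the saturated N-tosyl benzyl ether F9. Na in liquid NH3 then removes the benzyl and the tosyl group in one operation to give 19.

**Further compounds**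
F1 | step 8 | (2E,5R,6S)-5-(benzyloxy)-2,6-dimethyloct-2-enedial | O=C/C(C)=C/C[C@@H](OCc1ccccc1)[C@@H](C)CC=O
F2 | step 8 | (4aR,6R,7S,7aR)-6-(benzyloxy)-N,4,7-trimethyl-N-phenyl-1,4a,5,6,7,7a-hexahydrocyclopenta[c]pyran-1-amine, C1 epimers | c1ccccc1CO[C@@H]1C[C@@H]2[C@@H](C(N(C)c3ccccc3)OC=C2C)[C@@H]1C
F3 | step 8 | (4aR,6R,7S,7aR)-6-(benzyloxy)-4,7-dimethyl-1,4a,5,6,7,7a-hexahydrocyclopenta[c]pyran-1-ol, C1 epimers | c1ccccc1CO[C@@H]1C[C@@H]2[C@@H](C(O)OC=C2C)[C@@H]1C
F4 | step 8 | (4R,4aS,6R,7S,7aR)-6-(benzyloxy)-4,7-dimethyloctahydrocyclopenta[c]pyran-1-ol, C1 epimers | c1ccccc1CO[C@@H]1C[C@@H]2[C@@H](C(O)OC[C@@H]2C)[C@@H]1C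
F5 | step 8 | (2R)-2-[(1S,2R,3S,4R)-4-(benzyloxy)-2-(hydroxymethyl)-3-methylcyclopentyl]propan-1-ol | c1ccccc1CO[C@@H]1C[C@@H]([C@@H](C)CO)[C@@H](CO)[C@@H]1C
F6 | step 8 | bis(methanesulfonate) of F5 | c1ccccc1CO[C@@H]1C[C@@H]([C@@H](C)COS(C)(=O)=O)[C@@H](COS(C)(=O)=O)[C@@H]1C
F7 | step 8 | (4R,4aS,6R,7S,7aR)-6-(benzyloxy)-2,4,7-trimethyloctahydro-1H-cyclopenta[c]pyridine | c1ccccc1CO[C@@H]1C[C@@H]2[C@@H](CN(C)C[C@@H]2C)[C@@H]1C
F8 | step 9 | (4R,4aS,6R,7S,7aR)-4,7-dimethyl-2-tosyloctahydro-1H-cyclopenta[c]pyridine-1,6-diol, C1 epimers | O[C@@H]1C[C@@H]2[C@@H](C(O)N(S(=O)(=O)c3ccc(C)cc3)C[C@@H]2C)[C@@H]1C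
F9 | step 10 | (4R,4aS,6R,7S,7aR)-6-(benzyloxy)-4,7-dimethyl-2-tosyloctahydro-1H-cyclopenta[c]pyridine | c1ccccc1CO[C@@H]1C[C@@H]2[C@@H](CN(S(=O)(=O)c3ccc(C)cc3)C[C@@H]2C)[C@@H]1C
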